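**Retrosynthetic overview**
- The C3 stereocentre is set last, by enantioselective iridium-catalysed hydrogenation of an isoflav-3-ene, with MOM cleavage in the same flask.
- Rings A and C are formed together in one flask from a 4-alkynyl-4-hydroxycyclobutenone: thermal ring expansion gives the ring A quinone, then quinone to ortho-quinone methide tautomerization and oxa-6π closure gives ring C.
- The cyclobutenone comes from dimethyl squarate and the lithium acetylide of a 2-aryl-1,4-enyne that carries ring B.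
- The enyne comes from directed ortho-metalation and Negishi coupling of MOM-protected 2,3-dimethoxyphenol with a 2-bromo-1,4-enyne (from 2,3-dibromopropene and ethynyltrimethylsilane).
- Ring order: B is bought, A and C are made together, the stereocentre follows.

Assumption: dimethyl squarate is taken as a purchasable building block.
Assumption: the (4R,5R) catalyst in step 7 is taken to give (3S), by analogy with (E)-1,2-diaryl olefins and my recollection of the equol series; if the first run shows (3R), the mirror-image catalyst is used in the same step.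

**Step 1**
Reactants: 1 2,3-dimethoxyphenol
Product: 3 1,2-dimethoxy-3-(methoxymethoxy)benzene, via sodium 2,3-dimethoxyphenoxide 2 (not isolated)
Conditions: NaH (1.2 equiv), MOMCl (1.2 equiv), THF, 0 °C to rt
Reagents that add atoms: chloromethyl methyl ether (MOMCl), COCCl
Why: O-alkylation of the phenoxide (MOM protection) masks the acidic OH and installs the directing group for step 3.

**Step 2**
Reactants: 4 ethynyltrimethylsilane; 5 2,3-dibromoprop-1-ene
Product: 7 (4-bromopent-4-en-1-yn-1-yl)trimethylsilane, via alkynylmagnesium bromide 6 (not isolated)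
Conditions: EtMgBr (1.0 equiv), THF, 0 °C to rt; then CuBr (5 mol%), 5, 60 °C
Reagents that add atoms: none
Why: Copper-catalysed allylic alkynylation by the alkynyl Grignard reagent; SN2 and SN2' attack give the same 1,4-enyne and the vinylic C–Br bond is untouched.

**Step 3**
Reactants: 3 1,2-dimethoxy-3-(methoxymethoxy)benzene; 7 (4-bromopent-4-en-1-yn-1-yl)trimethylsilane
Product: 10 {4-[3,4-dimethoxy-2-(methoxymethoxy)phenyl]pent-4-en-1-yn-1-yl}trimethylsilane, via aryllithium 8 (not isolated), via arylzinc chloride 9 (not isolated)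
Conditions: n-BuLi (1.1 equiv), THF, 0 °C to rt; ZnCl2 (1.2 equiv), 0 °C; then 7, Pd(PPh3)4 (3 mol%), 55 °C
Reagents that add atoms: none
Why: Directed ortho-metalation (OMOM outcompetes OMe, so lithiation goes ortho to OMOM), lithium-to-zinc transmetalation and Negishi cross-coupling at the vinylic bromide.

**Step 4**
Reactants: 10 {4-[3,4-dimethoxy-2-(methoxymethoxy)phenyl]pent-4-en-1-yn-1-yl}trimethylsilane
Product: 11 1-(pent-1-en-4-yn-2-yl)-3,4-dimethoxy-2-(methoxymethoxy)benzene
Conditions: K2CO3 (0.2 equiv), MeOH, 0 °C to rt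
Reagents that add atoms: none
Why: Base-catalysed methanolysis of the alkynyl C–Si bond (protodesilylation), mild enough to leave the skipped enyne unisomerized.

**Step 5**
Reactants: 11 1-(pent-1-en-4-yn-2-yl)-3,4-dimethoxy-2-(methoxymethoxy)benzene; 12 dimethyl squarate (3,4-dimethoxycyclobut-3-ene-1,2-dione)
Product: 15 4-hydroxy-2,3-dimethoxy-4-{4-[3,4-dimethoxy-2-(methoxymethoxy)phenyl]pent-4-en-1-yn-1-yl}cyclobut-2-en-1-one (racemic at C4), via lithium acetylide 13 (not isolated), via lithium alkoxide 14 (not isolated)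
Conditions: n-BuLi (1.0 equiv), THF, −78 °C; then 12 (1.1 equiv), −78 °C; sat. aq NH4Cl, −78 °C to rt
Reagents that add atoms: none
Why: Kinetic deprotonation of the terminal alkyne and 1,2-addition of the acetylide to one squarate carbonyl (squarate alkynylation); the new carbinol centre is racemic but is destroyed in step 6.

**Step 6**
Reactants: 15 4-hydroxy-2,3-dimethoxy-4-{4-[3,4-dimethoxy-2-(methoxymethoxy)phenyl]pent-4-en-1-yn-1-yl}cyclobut-2-en-1-one
Product: 19 3-[3,4-dimethoxy-2-(methoxymethoxy)phenyl]-7,8-dimethoxy-2H-chromen-6-ol, via enynylketene 16 (not isolated), via allylquinone 17 (not isolated), via ortho-quinone methide 18 (not isolated)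
Conditions: degassed p-xylene (0.02 M), 138 °C, 30 min; then Et3N (2 equiv), 80 °C, same flask, Ar
Reagents that add atoms: none
Why: Proposed new method: heating opens the cyclobutenone (4π-electrocyclic) to a (Z)-enynylketene that closes to a ring A diradical and collapses by hydrogen transfer to the allylquinone (closest known reaction: Moore rearrangement of 4-alkynyl-4-hydroxycyclobutenones), and the amine then tautomerizes the quinone to a vinyl ortho-quinone methide that closes by oxa-6π-electrocyclization to the 2H-chromen-6-ol (closest known reaction: ubiquinone to ubichromenol isomerization), so rings A and C form in one flask; each half is precedented but the sequence has not been run on such a substrate.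

**Step 7**
Reactants: 19 3-[3,4-dimethoxy-2-(methoxymethoxy)phenyl]-7,8-dimethoxy-2H-chromen-6-ol
Product: 21 (3S)-3-(2-hydroxy-3,4-dimethoxyphenyl)-7,8-dimethoxy-3,4-dihydro-2H-chromen-6-ol, via MOM-protected (3S)-isoflavan 20 (not isolated)
Conditions: H2 (50 bar), [Ir(cod)(L)][B(3,5-(CF3)2C6H3)4] (1 mol%), CH2Cl2, rt; then vent, HCl (3 M in MeOH), 40 °C. Here cod = 1,5-cyclooctadiene and L = (4R,5R)-4-[2-(dicyclohexylphosphanyloxy)-1,3-diphenylpropan-2-yl]-5-methyl-2-phenyl-4,5-dihydro-1,3-oxazole.
Reagents that add atoms: none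
Why: Enantioselective iridium–P,N-catalysed hydrogenation of the trisubstituted (E)-1,2-diaryl-type olefin delivers H2 to one face and sets C3 as (S), and acid-catalysed acetal methanolysis then removes MOM without touching the stereocentre.

**Compound list**
1 | 2,3-dimethoxyphenol | COc1cccc(O)c1OC | starting material
2 | sodium 2,3-dimethoxyphenoxide | COc1cccc([O-])c1OC.[Na+] | intermediate
3 | 1,2-dimethoxy-3-(methoxymethoxy)benzene | COCOc1cccc(OC)c1OC | intermediate
4 | ethynyltrimethylsilane | C#C[Si](C)(C)C | starting material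
5 | 2,3-dibromoprop-1-ene | C=C(Br)CBr | starting material
6 | [(trimethylsilyl)ethynyl]magnesium bromide | C[Si](C)(C)C#C[Mg]Br | intermediate
7 | (4-bromopent-4-en-1-yn-1-yl)trimethylsilane | C=C(Br)CC#C[Si](C)(C)C | intermediate
8 | [3,4-dimethoxy-2-(methoxymethoxy)phenyl]lithium | [Li]c1ccc(OC)c(OC)c1OCOC | intermediate
9 | [3,4-dimethoxy-2-(methoxymethoxy)phenyl]zinc chloride | Cl[Zn]c1ccc(OC)c(OC)c1OCOC | intermediate
10 | {4-[3,4-dimethoxy-2-(methoxymethoxy)phenyl]pent-4-en-1-yn-1-yl}trimethylsilane | C=C(CC#C[Si](C)(C)C)c1ccc(OC)c(OC)c1OCOC | intermediate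
11 | 1-(pent-1-en-4-yn-2-yl)-3,4-dimethoxy-2-(methoxymethoxy)benzene | C=C(CC#C)c1ccc(OC)c(OC)c1OCOC | intermediate
12 | dimethyl squarate (3,4-dimethoxycyclobut-3-ene-1,2-dione) | COC1=C(OC)C(=O)C1=O | starting material
13 | lithium acetylide of 11 | [Li]C#CCC(=C)c1ccc(OC)c(OC)c1OCOC | intermediate
14 | lithium alkoxide of 15 | COC1=C(OC)C([O-])(C#CCC(=C)c2ccc(OC)c(OC)c2OCOC)C1=O.[Li+] | intermediate
15 | 4-hydroxy-2,3-dimethoxy-4-{4-[3,4-dimethoxy-2-(methoxymethoxy)phenyl]pent-4-en-1-yn-1-yl}cyclobut-2-en-1-one (racemic) | COC1=C(OC)C(O)(C#CCC(=C)c2ccc(OC)c(OC)c2OCOC)C1=O | intermediate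
16 | (3Z)-4-hydroxy-2,3-dimethoxy-8-[3,4-dimethoxy-2-(methoxymethoxy)phenyl]nona-1,3,8-trien-5-yn-1-one | COC(=C=O)/C(OC)=C(\C#CCC(=C)c1ccc(OC)c(OC)c1OCOC)O | intermediate
17 | 2,3-dimethoxy-5-{2-[3,4-dimethoxy-2-(methoxymethoxy)phenyl]prop-2-en-1-yl}cyclohexa-2,5-diene-1,4-dione | COC1=C(OC)C(=O)C(CC(=C)c2ccc(OC)c(OC)c2OCOC)=CC1=O | intermediate
18 | (6Z)-4-hydroxy-2,3-dimethoxy-6-{2-[3,4-dimethoxy-2-(methoxymethoxy)phenyl]prop-2-en-1-ylidene}cyclohexa-2,4-dien-1-one | O=C1C(OC)=C(OC)C(O)=C/C1=C/C(=C)c1ccc(OC)c(OC)c1OCOC | intermediate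
19 | 3-[3,4-dimethoxy-2-(methoxymethoxy)phenyl]-7,8-dimethoxy-2H-chromen-6-ol | COc1c(O)cc2C=C(COc2c1OC)c1ccc(OC)c(OC)c1OCOC | intermediate
20 | (3S)-3-[3,4-dimethoxy-2-(methoxymethoxy)phenyl]-7,8-dimethoxy-3,4-dihydro-2H-chromen-6-ol | COc1ccc([C@H]2COc3c(cc(O)c(OC)c3OC)C2)c(OCOC)c1OC | intermediate
21 | (3S)-3-(2-hydroxy-3,4-dimethoxyphenyl)-7,8-dimethoxy-3,4-dihydro-2H-chromen-6-ol | COc1ccc([C@H]2COc3c(cc(O)c(OC)c3OC)C2)c(O)c1OC | target

**Totals**
Total step count: 7. Longest linear sequence: 6 steps (steps 1, 3, 4, 5, 6, 7, from 2,3-dimethoxyphenol).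

**Three steps most likely to fail**

Step 6 (ring expansion and chromenol closure). The diradical may be diverted to a cyclopentenedione or captured by the styrene, or the quinone may be attacked by the amine. The fallback sets out from 15 and avoids the diradical. The alkyne of 15 is semihydrogenated (H2 1 atm, Pd/CaCO3 poisoned with Pb(OAc)2, quinoline, EtOAc) to 4-hydroxy-2,3-dimethoxy-4-{(1Z)-4-[3,4-dimethoxy-2-(methoxymethoxy)phenyl]penta-1,4-dien-1-yl}cyclobut-2-en-1-one F1. Heating F1 in toluene at 110 °C gives, by ring opening, 6π-electrocyclization and enolization, 2,3-dimethoxy-5-{2-[3,4-dimethoxy-2-(methoxymethoxy)phenyl]prop-2-en-1-yl}benzene-1,4-diol F2. Oxidation of F2 with Ag2O in Et2O gives the quinone, and the route is rejoined at 17, which is taken to 19 with Et3N as in the second stage of step 6.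

Step 7 (enantioselective hydrogenation). The free 6-OH and the ortho-substituted aryl group may lower rate or selectivity, and the sense of induction rests on analogy. The fallback sets out from 19 and replaces asymmetric catalysis by resolution. Hydrogenation over Pd/C (H2 1 atm, EtOAc) gives racemic 3-[3,4-dimethoxy-2-(methoxymethoxy)phenyl]-7,8-dimethoxy-3,4-dihydro-2H-chromen-6-ol F3. Preparative chiral supercritical-fluid chromatography on an amylose tris(3,5-dimethylphenylcarbamate) phase separates it, and the (3R)-3-[3,4-dimethoxy-2-(methoxymethoxy)phenyl]-7,8-dimethoxy-3,4-dihydro-2H-chromen-6-ol F4 is set aside. The route is rejoined at 20, which is deprotected as in the second stage of step 7.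

Step 3 (ortho-metalation and Negishi coupling). The hindered arylzinc may couple poorly, or the bromoenyne may not survive palladium. The fallback sets out from 8 and moves the bond formation from aryl–vinyl to allyl–alkynyl. Transmetalation of 8 with MgBr2·OEt2 gives [3,4-dimethoxy-2-(methoxymethoxy)phenyl]magnesium bromide F5. Copper-catalysed anti-carbomagnesiation of prop-2-yn-1-ol (pre-formed magnesium alkoxide, CuI 10 mol%, THF, reflux) gives 2-[3,4-dimethoxy-2-(methoxymethoxy)phenyl]prop-2-en-1-ol F6. Treatment with CBr4 and PPh3 (CH2Cl2, 0 °C) gives 1-(3-bromoprop-1-en-2-yl)-3,4-dimethoxy-2-(methoxymethoxy)benzene F7. Coupling of F7 with the Grignard reagent 6 (CuBr 5 mol%, THF) rejoins the route at 10.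

**Further compounds**
F1 | step 6 | 4-hydroxy-2,3-dimethoxy-4-{(1Z)-4-[3,4-dimethoxy-2-(methoxymethoxy)phenyl]penta-1,4-dien-1-yl}cyclobut-2-en-1-one | COC1=C(OC)C(O)(/C=C\CC(=C)c2ccc(OC)c(OC)c2OCOC)C1=O
F2 | step 6 | 2,3-dimethoxy-5-{2-[3,4-dimethoxy-2-(methoxymethoxy)phenyl]prop-2-en-1-yl}benzene-1,4-diol | COc1c(O)cc(CC(=C)c2ccc(OC)c(OC)c2OCOC)c(O)c1OC
F3 | step 7 | racemic 3-[3,4-dimethoxy-2-(methoxymethoxy)phenyl]-7,8-dimethoxy-3,4-dihydro-2H-chromen-6-ol | COc1ccc(C2COc3c(cc(O)c(OC)c3OC)C2)c(OCOC)c1OC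
F4 | step 7 | (3R)-3-[3,4-dimethoxy-2-(methoxymethoxy)phenyl]-7,8-dimethoxy-3,4-dihydro-2H-chromen-6-ol | COc1ccc([C@@H]2COc3c(cc(O)c(OC)c3OC)C2)c(OCOC)c1OC
F5 | step 3 | [3,4-dimethoxy-2-(methoxymethoxy)phenyl]magnesium bromide | Br[Mg]c1ccc(OC)c(OC)c1OCOC
F6 | step 3 | 2-[3,4-dimethoxy-2-(methoxymethoxy)phenyl]prop-2-en-1-ol | C=C(CO)c1ccc(OC)c(OC)c1OCOC
F7 | step 3 | 1-(3-bromoprop-1-en-2-yl)-3,4-dimethoxy-2-(methoxymethoxy)benzene | C=C(CBr)c1ccc(OC)c(OC)c1OCOC
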